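## Retrosynthetic overview

1. Ring A is the acetoxycyclohexene, ring B the epoxycyclohexane, ring C the butenolide. Ring carbons are numbered C1 (gem-dimethyl), C2, C3 (oxygenated), C4, C5 (methyl-bearing), C6 (chain-bearing); C7 is the first chain carbon.
2. The last bond is the central single bond of the pentaene, made by Stille coupling of ring A dienyl stannane 19 with ring B/ring C dienyl iodide 31. Ring C comes from Pd/Cu alkynylation and 5-exo-dig lactonisation of (E)-2,3-dibromoacrylic acid 26 with enynol 27; its remaining C–Br bond takes the ring B vinylstannane 24.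
3. Both carbocycles come from one C10 allylic alcohol, 10. Ring A is reached by Colvin homologation, Cadiot–Chodkiewicz coupling and zirconium-catalysed carboalumination; ring B by a Sharpless epoxidation that sets C5 and C6 relative to C3.
4. Key disconnection: the six-membered carbocycle is cut at C3–C4 and C1–C6 into two three-carbon pieces. This works because C4–C5–C6–C7 is an acetoacetate in disguise (C5 = ketone carbon, C7 = ester carbon, C4 and C6 nucleophilic), while C3 is a carbinol carbon and C1 a gem-dimethyl carbon two bonds away (the aldehyde carbon and the tertiary cation site of 3-methylbut-3-enal, both electrophilic).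
5. Order of ring formation: the cyclohexane ring common to A and B (step 2, C3 set by catalysis), then the oxirane of ring B (step 14), then butenolide ring C (step 20).

Key step: step 2

Assumptions: compounds 1, 3, 13, 18, 25 and 27 are bought. (R)-BINOL is taken to steer the dienol ether to the Re face of aldehyde 2, the sense known for this titanate with other aldehydes, which corresponds to the (5S) aldol 5; if the sense were opposite, (S)-BINOL would be used.

## Route

Step 1
Reactants: 1 3-methylbut-3-en-1-ol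
Product: 2 3-methylbut-3-enal
Conditions: Dess–Martin periodinane, NaHCO3, CH2Cl2, 0 °C; filtered cold and used at once as a dried solution
Reagents that add atoms: none
Why: Dess–Martin oxidation of the primary alcohol under buffered, non-acidic conditions should give the beta,gamma-unsaturated aldehyde without isomerisation to the conjugated enal.

Step 2
Reactants: 2 3-methylbut-3-enal; 3 1-methoxy-1,3-bis(trimethylsilyloxy)buta-1,3-diene
Product: 6 methyl (4S)-4-hydroxy-6,6-dimethyl-2-oxocyclohexane-1-carboxylate, via silyl aldol adduct 4 (not isolated), via hydroxy keto ester 5 (not isolated)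
Conditions: Ti(OiPr)4 (10 mol%), (R)-BINOL (10 mol%), 4 Å MS, THF, −78 °C to rt; CF3CO2H, 0 °C; volatiles off, then SnCl4 (1.5 equiv), CH2Cl2, 0 °C to rt
Reagents that add atoms: none
Why: The BINOL titanate binds aldehyde 2 and the unsubstituted terminal carbon of dienol ether 3 adds to the carbonyl (vinylogous Mukaiyama aldol, bond C3–C4) to give 4; CF3CO2H strips the silyl groups to 5, and SnCl4 then forms the tin enolate of the beta-keto ester while the HCl released protonates the 1,1-disubstituted alkene at CH2 to the tertiary cation at C1, which the enolate carbon C6 traps (bond C1–C6). Both halves are known reaction types, the Ti(OiPr)4/BINOL-catalysed aldol addition of this diene to aliphatic aldehydes and the SnCl4-mediated, beta-keto-ester-terminated cation–olefin cyclisation of 6-alkenyl acetoacetates to 3,3-dimethyl-2-(methoxycarbonyl)cyclohexanones, run here in one flask. The carbocycle closes 6-exo at the former alkene (its CH2 terminus ends as the second methyl group on C1) and enol-endo at the nucleophile, through a chair with the tin-chelated keto ester and the C3 oxygen equatorial. The only lasting stereocenter, C3 (C4 of 6), is set in the aldol stage by the chiral titanium catalyst (Re-face attack, S descriptor in 5 and 6) and is not touched by the cyclisation; the ester-bearing carbon is enolisable and is erased in step 4. The step needs terminal over internal attack of the dienol ether (the silyl enol ether terminus is the most nucleophilic site), 1,2-addition before any cation exists (the titanate does not protonate the isolated alkene) and C- over O-alkylation by the cation (O-alkylation to the cyclic enol ether is reversible under SnCl4, C–C bond formation is not). Retro-aldol cleavage and dehydration of the beta-hydroxy ketone should be held back by the low temperature and by chelation of tin between hydroxyl and keto ester.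

Step 3
Reactants: 6 methyl (4S)-4-hydroxy-6,6-dimethyl-2-oxocyclohexane-1-carboxylate
Product: 7 methyl (4S)-4-[(tert-butyldimethylsilyl)oxy]-6,6-dimethyl-2-oxocyclohexane-1-carboxylate
Conditions: tert-butyldimethylsilyl chloride, imidazole, DMF, rt; aqueous work-up
Reagents that add atoms: tert-butyldimethylsilyl chloride CC(C)(C)[Si](C)(C)Cl
Why: Silylation of the secondary alcohol should be clean, since any silyl enol ether of the keto ester is hydrolysed on work-up.

Step 4
Reactants: 7 methyl (4S)-4-[(tert-butyldimethylsilyl)oxy]-6,6-dimethyl-2-oxocyclohexane-1-carboxylate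
Product: 8 methyl (4S)-4-[(tert-butyldimethylsilyl)oxy]-6,6-dimethyl-2-{[(trifluoromethyl)sulfonyl]oxy}cyclohex-1-ene-1-carboxylate
Conditions: (CF3SO2)2O, iPr2NEt, CH2Cl2, −78 °C
Reagents that add atoms: trifluoromethanesulfonic anhydride O=S(=O)(OS(=O)(=O)C(F)(F)F)C(F)(F)F
Why: Enol triflate formation at the doubly activated position of the beta-keto ester fixes the double bond at C5=C6 and erases the undefined ester-bearing stereocenter.

Step 5
Reactants: 8 methyl (4S)-4-[(tert-butyldimethylsilyl)oxy]-6,6-dimethyl-2-{[(trifluoromethyl)sulfonyl]oxy}cyclohex-1-ene-1-carboxylate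
Product: 9 methyl (4R)-4-[(tert-butyldimethylsilyl)oxy]-2,6,6-trimethylcyclohex-1-ene-1-carboxylate
Conditions: Fe(acac)3 (5 mol%), MeMgBr, THF/NMP, −30 °C
Reagents that add atoms: methylmagnesium bromide C[Mg]Br
Why: Iron-catalysed Kumada-type cross-coupling of an enol triflate with a methyl Grignard reagent is fast at low temperature, tolerates ester and silyl ether, and installs the C5 methyl group (the descriptor changes from S to R only through the priority rules).

Step 6
Reactants: 9 methyl (4R)-4-[(tert-butyldimethylsilyl)oxy]-2,6,6-trimethylcyclohex-1-ene-1-carboxylate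
Product: 10 [(4R)-4-[(tert-butyldimethylsilyl)oxy]-2,6,6-trimethylcyclohex-1-en-1-yl]methanol
Conditions: iBu2AlH, CH2Cl2, −78 to 0 °C
Reagents that add atoms: none
Why: 1,2-Reduction of the hindered conjugated ester by the aluminium hydride should give the allylic alcohol that serves both rings.

Step 7
Reactants: 10 [(4R)-4-[(tert-butyldimethylsilyl)oxy]-2,6,6-trimethylcyclohex-1-en-1-yl]methanol
Product: 11 (4R)-4-[(tert-butyldimethylsilyl)oxy]-2,6,6-trimethylcyclohex-1-ene-1-carbaldehyde
Conditions: MnO2, CH2Cl2, rt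
Reagents that add atoms: none
Why: Allylic oxidation with MnO2 stops at the enal.

Step 8
Reactants: 11 (4R)-4-[(tert-butyldimethylsilyl)oxy]-2,6,6-trimethylcyclohex-1-ene-1-carbaldehyde
Product: 12 tert-butyl{[(1R)-4-ethynyl-3,5,5-trimethylcyclohex-3-en-1-yl]oxy}dimethylsilane
Conditions: Me3SiCHN2, LiN(iPr)2, THF, −78 °C to rt
Reagents that add atoms: (trimethylsilyl)diazomethane C[Si](C)(C)C=[N+]=[N-]
Why: Colvin rearrangement: the lithiated diazomethane adds to the aldehyde, Peterson elimination and loss of N2 give an alkylidene carbene, and its 1,2-shift yields the terminal alkyne with the aldehyde carbon as C7.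

Step 9
Reactants: 12 tert-butyl{[(1R)-4-ethynyl-3,5,5-trimethylcyclohex-3-en-1-yl]oxy}dimethylsilane; 13 (bromoethynyl)triisopropylsilane
Product: 14 tert-butyldimethyl{[(1R)-3,5,5-trimethyl-4-[4-(triisopropylsilyl)buta-1,3-diyn-1-yl]cyclohex-3-en-1-yl]oxy}silane
Conditions: CuCl (10 mol%), NH2OH·HCl, n-BuNH2, H2O/CH2Cl2, 0 °C
Reagents that add atoms: none
Why: Cadiot–Chodkiewicz coupling of the copper acetylide with a bromoalkyne should give the unsymmetrical 1,3-diyne without homocoupling.

Step 10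
Reactants: 14 tert-butyldimethyl{[(1R)-3,5,5-trimethyl-4-[4-(triisopropylsilyl)buta-1,3-diyn-1-yl]cyclohex-3-en-1-yl]oxy}silane
Product: 15 (1R)-4-(buta-1,3-diyn-1-yl)-3,5,5-trimethylcyclohex-3-en-1-ol
Conditions: Bu4NF (2.5 equiv), THF, 0 °C to rt
Reagents that add atoms: none
Why: Fluoride desilylation cleaves the alkynyl C–Si bond and the secondary silyl ether in the same operation.

Step 11
Reactants: 15 (1R)-4-(buta-1,3-diyn-1-yl)-3,5,5-trimethylcyclohex-3-en-1-ol
Product: 16 (1R)-4-[(3E)-4-iodo-3-methylbut-3-en-1-yn-1-yl]-3,5,5-trimethylcyclohex-3-en-1-ol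
Conditions: Me3Al (3 equiv), Cp2ZrCl2 (0.5 equiv), CH2Cl2, 0 °C to rt; then I2, THF, −30 °C
Reagents that add atoms: trimethylaluminium C[Al](C)C; iodine II
Why: Zirconium-catalysed carboalumination (Negishi) adds methyl and aluminium syn across the terminal alkyne of the conjugated diyne, methyl to the internal carbon, and iodinolysis with retention gives the (E)-iodide; the hindered ring-bound alkyne should not react and the hydroxyl is masked in situ as its aluminium alkoxide.

Step 12
Reactants: 16 (1R)-4-[(3E)-4-iodo-3-methylbut-3-en-1-yn-1-yl]-3,5,5-trimethylcyclohex-3-en-1-ol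
Product: 17 (1R)-4-[(3E)-4-iodo-3-methylbut-3-en-1-yn-1-yl]-3,5,5-trimethylcyclohex-3-en-1-yl acetate
Conditions: Ac2O, pyridine, DMAP (cat.), CH2Cl2, 0 °C to rt
Reagents that add atoms: acetic anhydride CC(=O)OC(C)=O
Why: DMAP-catalysed acetylation of the secondary alcohol installs the acetate of the target.

Step 13
Reactants: 17 (1R)-4-[(3E)-4-iodo-3-methylbut-3-en-1-yn-1-yl]-3,5,5-trimethylcyclohex-3-en-1-yl acetate; 18 (E)-1,2-bis(tributylstannyl)ethene
Product: 19 (1R)-3,5,5-trimethyl-4-[(3E,5E)-3-methyl-6-(tributylstannyl)hexa-3,5-dien-1-yn-1-yl]cyclohex-3-en-1-yl acetate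
Conditions: PdCl2(MeCN)2 (5 mol%), 18 (3 equiv), DMF, rt
Reagents that add atoms: none
Why: Stille coupling proceeds with retention at both sp2 carbons, and the excess of distannane should hold the reaction at mono-coupling, leaving an (E)-vinylstannane for the final union.

Step 14
Reactants: 10 [(4R)-4-[(tert-butyldimethylsilyl)oxy]-2,6,6-trimethylcyclohex-1-en-1-yl]methanol
Product: 20 [(1R,4S,6R)-4-[(tert-butyldimethylsilyl)oxy]-2,2,6-trimethyl-7-oxabicyclo[4.1.0]heptan-1-yl]methanol
Conditions: Ti(OiPr)4, D-(−)-diethyl tartrate, tBuOOH, 4 Å MS, CH2Cl2, −20 °C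
Reagents that add atoms: tert-butyl hydroperoxide CC(C)(C)OO
Why: Sharpless asymmetric epoxidation with D-(−)-tartrate should deliver oxygen to the face of the tetrasubstituted C5=C6 bond opposite to the C3 silyloxy group, so C5 and C6 of ring B are set by the reagent relative to the catalytically set C3.

Step 15
Reactants: 20 [(1R,4S,6R)-4-[(tert-butyldimethylsilyl)oxy]-2,2,6-trimethyl-7-oxabicyclo[4.1.0]heptan-1-yl]methanol
Product: 21 (1S,4S,6R)-4-[(tert-butyldimethylsilyl)oxy]-2,2,6-trimethyl-7-oxabicyclo[4.1.0]heptane-1-carbaldehyde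
Conditions: Pr4N[RuO4] (5 mol%), N-methylmorpholine N-oxide, 4 Å MS, CH2Cl2, rt
Reagents that add atoms: none
Why: Ley–Griffith oxidation of the primary epoxy alcohol gives an aldehyde that has no alpha hydrogen and cannot epimerise.

Step 16
Reactants: 21 (1S,4S,6R)-4-[(tert-butyldimethylsilyl)oxy]-2,2,6-trimethyl-7-oxabicyclo[4.1.0]heptane-1-carbaldehyde
Product: 22 tert-butyl{[(1R,3S,6R)-6-ethynyl-1,5,5-trimethyl-7-oxabicyclo[4.1.0]heptan-3-yl]oxy}dimethylsilane
Conditions: dimethyl (1-diazo-2-oxopropyl)phosphonate, K2CO3, MeOH, 0 °C to rt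
Reagents that add atoms: dimethyl (1-diazo-2-oxopropyl)phosphonate COP(=O)(OC)C(=[N+]=[N-])C(C)=O
Why: Ohira–Bestmann homologation converts the non-enolisable aldehyde into the terminal alkyne under mildly basic conditions that spare epoxide and silyl ether.

Step 17
Reactants: 22 tert-butyl{[(1R,3S,6R)-6-ethynyl-1,5,5-trimethyl-7-oxabicyclo[4.1.0]heptan-3-yl]oxy}dimethylsilane
Product: 23 (1R,3S,6R)-6-ethynyl-1,5,5-trimethyl-7-oxabicyclo[4.1.0]heptan-3-ol
Conditions: Bu4NF, THF, rt
Reagents that add atoms: none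
Why: Fluoride desilylation frees the secondary alcohol before the sensitive butenolide is present.

Step 18
Reactants: 23 (1R,3S,6R)-6-ethynyl-1,5,5-trimethyl-7-oxabicyclo[4.1.0]heptan-3-ol
Product: 24 (1R,3S,6S)-1,5,5-trimethyl-6-[(E)-2-(tributylstannyl)ethenyl]-7-oxabicyclo[4.1.0]heptan-3-ol
Conditions: Bu3SnH, PdCl2(PPh3)2 (2 mol%), THF, 0 °C
Reagents that add atoms: tributyltin hydride CCCC[SnH](CCCC)CCCC
Why: Palladium-catalysed syn hydrostannation of the terminal alkyne should place tin on the terminal carbon, away from the quaternary epoxide carbon, giving the (E)-vinylstannane.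

Step 19
Reactants: 25 prop-2-ynoic acid
Product: 26 (2E)-2,3-dibromoprop-2-enoic acid
Conditions: Br2, CHCl3, 0 °C to rt
Reagents that add atoms: bromine BrBr
Why: Anti addition of bromine to the alkyne gives the (E)-dibromide, in which the C3 bromine is cis to the carboxyl group.

Step 20
Reactants: 26 (2E)-2,3-dibromoprop-2-enoic acid; 27 (2E)-3-methylpent-2-en-4-yn-1-ol
Product: 28 (5Z)-3-bromo-5-[(2E)-4-hydroxy-2-methylbut-2-en-1-ylidene]furan-2(5H)-one
Conditions: Pd(PPh3)4 (5 mol%), CuI (10 mol%), Et3N, MeCN, rt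
Reagents that add atoms: none
Why: Sonogashira coupling at the more electrophilic beta C–Br bond, followed in the same flask by 5-exo-dig anti-oxymetalation and protodemetalation of the (Z)-2-en-4-ynoic acid, should give the (Z)-alkylidenebutenolide with the alpha bromide kept for step 21.

Step 21
Reactants: 28 (5Z)-3-bromo-5-[(2E)-4-hydroxy-2-methylbut-2-en-1-ylidene]furan-2(5H)-one; 24 (1R,3S,6S)-1,5,5-trimethyl-6-[(E)-2-(tributylstannyl)ethenyl]-7-oxabicyclo[4.1.0]heptan-3-ol
Product: 29 (5Z)-3-[(E)-2-[(1S,4S,6R)-4-hydroxy-2,2,6-trimethyl-7-oxabicyclo[4.1.0]heptan-1-yl]ethenyl]-5-[(2E)-4-hydroxy-2-methylbut-2-en-1-ylidene]furan-2(5H)-one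
Conditions: Pd2(dba)3 (2.5 mol%), AsPh3 (20 mol%), CuI (10 mol%), DMF, rt
Reagents that add atoms: none
Why: Stille coupling of the 3-bromobutenolide with the (E)-vinylstannane proceeds with retention of alkene geometry under neutral conditions that tolerate the epoxide, both hydroxyls and the ylidene lactone.

Step 22
Reactants: 29 (5Z)-3-[(E)-2-[(1S,4S,6R)-4-hydroxy-2,2,6-trimethyl-7-oxabicyclo[4.1.0]heptan-1-yl]ethenyl]-5-[(2E)-4-hydroxy-2-methylbut-2-en-1-ylidene]furan-2(5H)-one
Product: 30 (2E)-4-[(2Z)-4-[(E)-2-[(1S,4S,6R)-4-hydroxy-2,2,6-trimethyl-7-oxabicyclo[4.1.0]heptan-1-yl]ethenyl]-5-oxofuran-2(5H)-ylidene]-3-methylbut-2-enal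
Conditions: MnO2, CH2Cl2, rt
Reagents that add atoms: none
Why: MnO2 oxidises only the primary allylic alcohol and leaves the saturated secondary alcohol of ring B untouched.

Step 23
Reactants: 30 (2E)-4-[(2Z)-4-[(E)-2-[(1S,4S,6R)-4-hydroxy-2,2,6-trimethyl-7-oxabicyclo[4.1.0]heptan-1-yl]ethenyl]-5-oxofuran-2(5H)-ylidene]-3-methylbut-2-enal
Product: 31 (5Z)-3-[(E)-2-[(1S,4S,6R)-4-hydroxy-2,2,6-trimethyl-7-oxabicyclo[4.1.0]heptan-1-yl]ethenyl]-5-[(2E,4E)-5-iodo-2-methylpenta-2,4-dien-1-ylidene]furan-2(5H)-one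
Conditions: CrCl2, CHI3, THF/dioxane, 0 °C
Reagents that add atoms: iodoform IC(I)I
Why: Takai olefination homologates the enal by one carbon to the (E)-vinyl iodide.

Step 24
Reactants: 19 (1R)-3,5,5-trimethyl-4-[(3E,5E)-3-methyl-6-(tributylstannyl)hexa-3,5-dien-1-yn-1-yl]cyclohex-3-en-1-yl acetate; 31 (5Z)-3-[(E)-2-[(1S,4S,6R)-4-hydroxy-2,2,6-trimethyl-7-oxabicyclo[4.1.0]heptan-1-yl]ethenyl]-5-[(2E,4E)-5-iodo-2-methylpenta-2,4-dien-1-ylidene]furan-2(5H)-one
Product: 32 pyrrhoxanthin (CNP0337675.1)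
Conditions: Pd2(dba)3 (5 mol%), AsPh3 (40 mol%), NMP, rt, dark
Reagents that add atoms: none
Why: Stille coupling of dienyl stannane and dienyl iodide forms the central single bond of the pentaene with retention of all double-bond geometries, and ligand-poor palladium at room temperature should spare acetate, epoxide, free alcohol and ylidenebutenolide.

## Compound list

1 | 3-methylbut-3-en-1-ol | CC(=C)CCO | starting material
2 | 3-methylbut-3-enal | CC(=C)CC=O | intermediate
3 | 1-methoxy-1,3-bis(trimethylsilyloxy)buta-1,3-diene | COC(=CC(=C)O[Si](C)(C)C)O[Si](C)(C)C | starting material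
4 | methyl (5S)-7-methyl-3-oxo-5-(trimethylsilyloxy)oct-7-enoate | C[Si](C)(C)O[C@@H](CC(C)=C)CC(=O)CC(=O)OC | intermediate
5 | methyl (5S)-5-hydroxy-7-methyl-3-oxooct-7-enoate | O[C@@H](CC(C)=C)CC(=O)CC(=O)OC | intermediate
6 | methyl (4S)-4-hydroxy-6,6-dimethyl-2-oxocyclohexane-1-carboxylate (C1 undefined, keto/enol) | O[C@@H]1CC(=O)C(C(=O)OC)C(C)(C)C1 | intermediate
7 | methyl (4S)-4-[(tert-butyldimethylsilyl)oxy]-6,6-dimethyl-2-oxocyclohexane-1-carboxylate | CC(C)(C)[Si](C)(C)O[C@@H]1CC(=O)C(C(=O)OC)C(C)(C)C1 | intermediate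
8 | methyl (4S)-4-[(tert-butyldimethylsilyl)oxy]-6,6-dimethyl-2-{[(trifluoromethyl)sulfonyl]oxy}cyclohex-1-ene-1-carboxylate | CC(C)(C)[Si](C)(C)O[C@@H]1CC(OS(=O)(=O)C(F)(F)F)=C(C(=O)OC)C(C)(C)C1 | intermediate
9 | methyl (4R)-4-[(tert-butyldimethylsilyl)oxy]-2,6,6-trimethylcyclohex-1-ene-1-carboxylate | CC(C)(C)[Si](C)(C)O[C@@H]1CC(C)=C(C(=O)OC)C(C)(C)C1 | intermediate
10 | [(4R)-4-[(tert-butyldimethylsilyl)oxy]-2,6,6-trimethylcyclohex-1-en-1-yl]methanol | CC(C)(C)[Si](C)(C)O[C@@H]1CC(C)=C(CO)C(C)(C)C1 | intermediate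
11 | (4R)-4-[(tert-butyldimethylsilyl)oxy]-2,6,6-trimethylcyclohex-1-ene-1-carbaldehyde | CC(C)(C)[Si](C)(C)O[C@@H]1CC(C)=C(C=O)C(C)(C)C1 | intermediate
12 | tert-butyl{[(1R)-4-ethynyl-3,5,5-trimethylcyclohex-3-en-1-yl]oxy}dimethylsilane | CC(C)(C)[Si](C)(C)O[C@@H]1CC(C)=C(C#C)C(C)(C)C1 | intermediate
13 | (bromoethynyl)triisopropylsilane | BrC#C[Si](C(C)C)(C(C)C)C(C)C | starting material
14 | tert-butyldimethyl{[(1R)-3,5,5-trimethyl-4-[4-(triisopropylsilyl)buta-1,3-diyn-1-yl]cyclohex-3-en-1-yl]oxy}silane | CC(C)(C)[Si](C)(C)O[C@@H]1CC(C)=C(C#CC#C[Si](C(C)C)(C(C)C)C(C)C)C(C)(C)C1 | intermediate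
15 | (1R)-4-(buta-1,3-diyn-1-yl)-3,5,5-trimethylcyclohex-3-en-1-ol | O[C@@H]1CC(C)=C(C#CC#C)C(C)(C)C1 | intermediate
16 | (1R)-4-[(3E)-4-iodo-3-methylbut-3-en-1-yn-1-yl]-3,5,5-trimethylcyclohex-3-en-1-ol | O[C@@H]1CC(C)=C(C#C/C(C)=C/I)C(C)(C)C1 | intermediate
17 | (1R)-4-[(3E)-4-iodo-3-methylbut-3-en-1-yn-1-yl]-3,5,5-trimethylcyclohex-3-en-1-yl acetate | CC(=O)O[C@@H]1CC(C)=C(C#C/C(C)=C/I)C(C)(C)C1 | intermediate
18 | (E)-1,2-bis(tributylstannyl)ethene | CCCC[Sn](CCCC)(CCCC)/C=C/[Sn](CCCC)(CCCC)CCCC | starting material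
19 | (1R)-3,5,5-trimethyl-4-[(3E,5E)-3-methyl-6-(tributylstannyl)hexa-3,5-dien-1-yn-1-yl]cyclohex-3-en-1-yl acetate | CC(=O)O[C@@H]1CC(C)=C(C#C/C(C)=C/C=C/[Sn](CCCC)(CCCC)CCCC)C(C)(C)C1 | intermediate
20 | [(1R,4S,6R)-4-[(tert-butyldimethylsilyl)oxy]-2,2,6-trimethyl-7-oxabicyclo[4.1.0]heptan-1-yl]methanol | OC[C@@]12O[C@]1(C)C[C@@H](O[Si](C)(C)C(C)(C)C)CC2(C)C | intermediate
21 | (1S,4S,6R)-4-[(tert-butyldimethylsilyl)oxy]-2,2,6-trimethyl-7-oxabicyclo[4.1.0]heptane-1-carbaldehyde | O=C[C@@]12O[C@]1(C)C[C@@H](O[Si](C)(C)C(C)(C)C)CC2(C)C | intermediate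
22 | tert-butyl{[(1R,3S,6R)-6-ethynyl-1,5,5-trimethyl-7-oxabicyclo[4.1.0]heptan-3-yl]oxy}dimethylsilane | C#C[C@@]12O[C@]1(C)C[C@@H](O[Si](C)(C)C(C)(C)C)CC2(C)C | intermediate
23 | (1R,3S,6R)-6-ethynyl-1,5,5-trimethyl-7-oxabicyclo[4.1.0]heptan-3-ol | C#C[C@@]12O[C@]1(C)C[C@@H](O)CC2(C)C | intermediate
24 | (1R,3S,6S)-1,5,5-trimethyl-6-[(E)-2-(tributylstannyl)ethenyl]-7-oxabicyclo[4.1.0]heptan-3-ol | CCCC[Sn](CCCC)(CCCC)/C=C/[C@@]12O[C@]1(C)C[C@@H](O)CC2(C)C | intermediate
25 | prop-2-ynoic acid | OC(=O)C#C | starting material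
26 | (2E)-2,3-dibromoprop-2-enoic acid | OC(=O)/C(Br)=C\Br | intermediate
27 | (2E)-3-methylpent-2-en-4-yn-1-ol | C#C/C(C)=C/CO | starting material
28 | (5Z)-3-bromo-5-[(2E)-4-hydroxy-2-methylbut-2-en-1-ylidene]furan-2(5H)-one | OC/C=C(C)/C=C2C=C(Br)C(=O)O/2 | intermediate
29 | (5Z)-3-[(E)-2-[(1S,4S,6R)-4-hydroxy-2,2,6-trimethyl-7-oxabicyclo[4.1.0]heptan-1-yl]ethenyl]-5-[(2E)-4-hydroxy-2-methylbut-2-en-1-ylidene]furan-2(5H)-one | OC/C=C(C)/C=C2C=C(/C=C/[C@@]34O[C@]3(C)C[C@@H](O)CC4(C)C)C(=O)O/2 | intermediate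
30 | (2E)-4-[(2Z)-4-[(E)-2-[(1S,4S,6R)-4-hydroxy-2,2,6-trimethyl-7-oxabicyclo[4.1.0]heptan-1-yl]ethenyl]-5-oxofuran-2(5H)-ylidene]-3-methylbut-2-enal | O=C/C=C(C)/C=C2C=C(/C=C/[C@@]34O[C@]3(C)C[C@@H](O)CC4(C)C)C(=O)O/2 | intermediate
31 | (5Z)-3-[(E)-2-[(1S,4S,6R)-4-hydroxy-2,2,6-trimethyl-7-oxabicyclo[4.1.0]heptan-1-yl]ethenyl]-5-[(2E,4E)-5-iodo-2-methylpenta-2,4-dien-1-ylidene]furan-2(5H)-one | I/C=C/C=C(C)/C=C2C=C(/C=C/[C@@]34O[C@]3(C)C[C@@H](O)CC4(C)C)C(=O)O/2 | intermediate
32 | pyrrhoxanthin (CNP0337675.1) | CC(=O)O[C@@H]1CC(C)=C(C#C/C(C)=C/C=C/C=C/C=C(C)/C=C2C=C(/C=C/[C@@]34O[C@]3(C)C[C@@H](O)CC4(C)C)C(=O)O/2)C(C)(C)C1 | target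
33 | (4R,6R)-4-hydroxy-2,2,6-trimethylcyclohexan-1-one (used only in the fallback to step 2) | O[C@@H]1C[C@@H](C)C(=O)C(C)(C)C1 | starting material
34 | 3-bromofuran-2(5H)-one (used only in the fallback to step 20) | BrC1=CCOC1=O | starting material
35 | (2E)-3-formylbut-2-en-1-yl acetate (used only in the fallback to step 20) | CC(=O)OC/C=C(C)/C=O | starting material
36 | (2E)-3-(tributylstannyl)prop-2-en-1-ol (used only in the fallback to step 23) | CCCC[Sn](CCCC)(CCCC)/C=C/CO | starting material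

## Step count and risks

Total step count: 24. Longest linear sequence: 15 steps (steps 1–6, 14–18, 21–24).

**Step 2.** The catalyst may discriminate the faces of the small beta,gamma-unsaturated aldehyde poorly, and 2 may isomerise to the conjugated enal before it is consumed. Under SnCl4 the beta-hydroxy ketone may also cleave by retro-aldol reaction, dehydrate or lactonise faster than the tertiary cation is trapped at carbon. The fallback uses a purchased ring and no cationic cyclisation; it sets out from ketone 33, whose carbinol carbon already has the needed configuration, and comes back to the route at ester 9. Silylation of 33 (tert-butyldimethylsilyl chloride, imidazole, DMF) should give (4R,6R)-4-[(tert-butyldimethylsilyl)oxy]-2,2,6-trimethylcyclohexan-1-one F1. Deprotonation at the only enolisable position with KN(SiMe3)2 and trapping with PhN(SO2CF3)2 (THF, −78 °C) should give (4R)-4-[(tert-butyldimethylsilyl)oxy]-2,6,6-trimethylcyclohex-1-en-1-yl trifluoromethanesulfonate F2. Palladium-catalysed methoxycarbonylation of F2 (Pd(OAc)2, PPh3, CO, MeOH, Et3N, DMF, 60 °C) should give 9.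

**Step 23.** Divalent chromium may reduce or oligomerise the electron-poor ylidenebutenolide dienal, the free hydroxyl may slow the reaction, and E selectivity may be incomplete. The fallback avoids the iodide and makes the last bond by Julia–Kocienski olefination; it sets out from iodide 17 and comes back to the route at target 32, using aldehyde 30 directly. Stille coupling of 17 with stannane 36 (PdCl2(MeCN)2, DMF, rt) should give (1R)-4-[(3E,5E)-7-hydroxy-3-methylhepta-3,5-dien-1-yn-1-yl]-3,5,5-trimethylcyclohex-3-en-1-yl acetate F3. Mitsunobu reaction with 1-phenyl-1H-tetrazole-5-thiol (PPh3, diisopropyl azodicarboxylate, THF) should give (1R)-3,5,5-trimethyl-4-[(3E,5E)-3-methyl-7-[(1-phenyl-1H-tetrazol-5-yl)sulfanyl]hepta-3,5-dien-1-yn-1-yl]cyclohex-3-en-1-yl acetate F4. Oxidation (H2O2, (NH4)6Mo7O24, EtOH) should give the corresponding (1-phenyl-1H-tetrazol-5-yl)sulfonyl compound F5. Metalation of F5 with KN(SiMe3)2 in the presence of 30 (THF, −78 °C, a second equivalent of base for the free hydroxyl) should give 32; a Z portion at the new double bond would be equilibrated to all-E in benzene in daylight with a trace of iodine.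

**Step 20.** Oxidative addition may not discriminate cleanly between the two C–Br bonds, the bromo acid may decarboxylate, and the cyclisation may take the 6-endo course to a pyranone. In the fallback ring C is bought and the exocyclic double bond is made by aldol addition and elimination; it sets out from bromofuranone 34 and comes back to the route at 28. Silylation of 34 (tert-butyldimethylsilyl triflate, Et3N, CH2Cl2, 0 °C) should give [(3-bromofuran-2-yl)oxy](tert-butyl)dimethylsilane F6. Vinylogous Mukaiyama aldol addition of F6 to aldehyde 35 (BF3·OEt2, CH2Cl2, −78 °C) should give (2E)-4-(4-bromo-5-oxo-2,5-dihydrofuran-2-yl)-4-hydroxy-3-methylbut-2-en-1-yl acetate F7 as a diastereomer mixture. Mesylation and elimination (MsCl, Et3N, then DBU, CH2Cl2) should give (2E)-4-[(2Z)-4-bromo-5-oxofuran-2(5H)-ylidene]-3-methylbut-2-en-1-yl acetate F8, any E isomer at the ylidene bond being equilibrated to Z with a trace of iodine. Methanolysis of the acetate (K2CO3, MeOH, 0 °C) should give 28.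

## Further compounds

F1 | step 2 | (4R,6R)-4-[(tert-butyldimethylsilyl)oxy]-2,2,6-trimethylcyclohexan-1-one | CC(C)(C)[Si](C)(C)O[C@@H]1C[C@@H](C)C(=O)C(C)(C)C1
F2 | step 2 | (4R)-4-[(tert-butyldimethylsilyl)oxy]-2,6,6-trimethylcyclohex-1-en-1-yl trifluoromethanesulfonate | CC(C)(C)[Si](C)(C)O[C@@H]1CC(C)=C(OS(=O)(=O)C(F)(F)F)C(C)(C)C1
F3 | step 23 | (1R)-4-[(3E,5E)-7-hydroxy-3-methylhepta-3,5-dien-1-yn-1-yl]-3,5,5-trimethylcyclohex-3-en-1-yl acetate | CC(=O)O[C@@H]1CC(C)=C(C#C/C(C)=C/C=C/CO)C(C)(C)C1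
F4 | step 23 | (1R)-3,5,5-trimethyl-4-[(3E,5E)-3-methyl-7-[(1-phenyl-1H-tetrazol-5-yl)sulfanyl]hepta-3,5-dien-1-yn-1-yl]cyclohex-3-en-1-yl acetate | CC(=O)O[C@@H]1CC(C)=C(C#C/C(C)=C/C=C/CSc2nnnn2-c2ccccc2)C(C)(C)C1
F5 | step 23 | (1R)-3,5,5-trimethyl-4-[(3E,5E)-3-methyl-7-[(1-phenyl-1H-tetrazol-5-yl)sulfonyl]hepta-3,5-dien-1-yn-1-yl]cyclohex-3-en-1-yl acetate | CC(=O)O[C@@H]1CC(C)=C(C#C/C(C)=C/C=C/CS(=O)(=O)c2nnnn2-c2ccccc2)C(C)(C)C1
F6 | step 20 | [(3-bromofuran-2-yl)oxy](tert-butyl)dimethylsilane | CC(C)(C)[Si](C)(C)Oc1occc1Br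
F7 | step 20 | (2E)-4-(4-bromo-5-oxo-2,5-dihydrofuran-2-yl)-4-hydroxy-3-methylbut-2-en-1-yl acetate | CC(=O)OC/C=C(C)/C(O)C1OC(=O)C(Br)=C1
F8 | step 20 | (2E)-4-[(2Z)-4-bromo-5-oxofuran-2(5H)-ylidene]-3-methylbut-2-en-1-yl acetate | CC(=O)OC/C=C(C)/C=C2C=C(Br)C(=O)O/2
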